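**Retrosynthetic overview**
1. The strategy rests on the hexasubstituted right benzene ring (C4a′, C5′, C6′, C7′, C8′, C8a′): the lactone carbonyl C1′ on C8a′ is ortho to the 8′-hydroxyl and para to the 6′-hydroxyl, and C7′ between the two hydroxyls carries the CH2 bridge.
2. Last disconnections: the O2–C1=C8a quinone-methide ring (orthoformate formylation and cyclisation of the left resorcinol), the two aryl methyl ethers, and the C1′–O2′ lactone bond.
3. Key disconnection: C5′–C4a′ and C8′–C8a′, i.e. a 1-methoxy-1,3-bis(silyloxy)diene carrying the left arene on its central carbon plus a chiral ynoate, aromatised by loss of methanol.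
4. The ynoate comes from methyl (R)-3-hydroxybutanoate (anti-methylation, alkynylation, carboxylation); the diene comes from methyl 3-oxopentanoate and a left-arm benzylic bromide built from 1-bromo-3,5-dimethoxybenzene and (2S,3S)-2,3-epoxybutane.
5. Ring order: left benzene ring (bought), right benzene ring (step 17), lactone ring (step 18), pyran ring of the quinone methide (step 20).

Key step: step 17

Remark: the target is drawn as the 8-oxo-6-hydroxy tautomer of the left quinone methide; this and the 6-oxo-8-hydroxy form interconvert by proton shift, so step 20 is taken to deliver the compound as drawn. Unprimed locants refer to the left isochromene half, primed locants to the right isochromanone half.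

**Route**

Step 1
Reactants: 1 methyl (R)-3-hydroxybutanoate
Product: 3 methyl (2R,3R)-3-hydroxy-2-methylbutanoate, via dilithium alkoxide enolate 2 (not isolated)
Conditions: LDA (2.2 equiv), THF, −78 → −20 °C; MeI, DMPU, −78 → 0 °C; then H2O
Reagents that add atoms: iodomethane, CI
Why: Fráter–Seebach alkylation, in which the chelated alkoxide enolate is methylated on the face anti to the C3 methyl group, so the new C2 centre should be R (anti to the 3R carbinol).

Step 2
Reactants: 3 methyl (2R,3R)-3-hydroxy-2-methylbutanoate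
Product: 4 methyl (2R,3R)-3-(tert-butyldimethylsilyloxy)-2-methylbutanoate
Conditions: TBSCl, imidazole, DMF, rt
Reagents that add atoms: tert-butyldimethylsilyl chloride, CC(C)(C)[Si](C)(C)Cl
Why: Standard silylation of a secondary alcohol; imidazole does not enolise the ester, so both centres are kept.

Step 3
Reactants: 4 methyl (2R,3R)-3-(tert-butyldimethylsilyloxy)-2-methylbutanoate
Product: 5 (2R,3R)-3-(tert-butyldimethylsilyloxy)-2-methylbutanal
Conditions: DIBAL-H (1.1 equiv), CH2Cl2, −78 °C; then aq. Rochelle salt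
Reagents that add atoms: none
Why: Partial ester reduction with DIBAL-H, in which the aluminium hemiacetal is stable at −78 °C and releases the aldehyde only on the non-basic work-up, so the α-centre should not epimerise.

Step 4
Reactants: 5 (2R,3R)-3-(tert-butyldimethylsilyloxy)-2-methylbutanal
Product: 6 (3S,4R)-4-(tert-butyldimethylsilyloxy)-3-methylpent-1-yne
Conditions: dimethyl (1-diazo-2-oxopropyl)phosphonate, K2CO3, MeOH, 0 °C → rt
Reagents that add atoms: dimethyl (1-diazo-2-oxopropyl)phosphonate, CC(=O)C(=[N+]=[N-])P(=O)(OC)OC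
Why: Seyferth–Gilbert homologation in the Ohira–Bestmann variant gives the terminal alkyne under mild carbonate/methanol conditions with the geometry at the α-carbon kept (its descriptor becomes S only through the CIP priorities).

Step 5
Reactants: 6 (3S,4R)-4-(tert-butyldimethylsilyloxy)-3-methylpent-1-yne
Product: 8 methyl (4S,5R)-5-(tert-butyldimethylsilyloxy)-4-methylhex-2-ynoate, via lithium acetylide 7 (not isolated)
Conditions: n-BuLi, THF, −78 °C; ClCO2Me, −78 → 0 °C
Reagents that add atoms: methyl chloroformate, COC(=O)Cl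
Why: Deprotonation of the terminal alkyne and C-acylation of the acetylide with a chloroformate is a standard ynoate synthesis that does not touch the propargylic centre.

Step 6
Reactants: 9 1-bromo-3,5-dimethoxybenzene; 10 (2S,3S)-2,3-epoxybutane
Product: 12 (2S,3S)-3-(3,5-dimethoxyphenyl)butan-2-ol, via 3,5-dimethoxyphenylmagnesium bromide 11 (not isolated)
Conditions: Mg, THF, reflux; then CuI (10 mol%), 10, −30 → 0 °C; then H2O
Reagents that add atoms: none
Why: Copper-catalysed SN2 opening of the C2-symmetric trans-epoxide by the aryl Grignard reagent proceeds with inversion at the attacked carbon (either carbon gives the same product), which sets the benzylic centre as S and leaves the carbinol S.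

Step 7
Reactants: 12 (2S,3S)-3-(3,5-dimethoxyphenyl)butan-2-ol
Product: 14 (2R,3S)-3-(3,5-dimethoxyphenyl)butan-2-ol, via inverted 4-nitrobenzoate ester 13 (not isolated)
Conditions: 4-nitrobenzoic acid, PPh3, DIAD, THF, 0 °C → rt; then K2CO3 (cat.), MeOH, rt
Reagents that add atoms: 4-nitrobenzoic acid, O=C(O)c1ccc(cc1)[N+](=O)[O-]
Why: Mitsunobu inversion turns the 2S carbinol into 2R by SN2 attack of the carboxylate on the oxyphosphonium salt (aryl participation should be weak because both methoxy groups are meta to the ipso carbon), and carbonate-catalysed methanolysis frees the alcohol.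

Step 8
Reactants: 14 (2R,3S)-3-(3,5-dimethoxyphenyl)butan-2-ol
Product: 15 tert-butyl{[(2R,3S)-3-(3,5-dimethoxyphenyl)butan-2-yl]oxy}dimethylsilane
Conditions: TBSCl, imidazole, DMF, rt
Reagents that add atoms: tert-butyldimethylsilyl chloride, CC(C)(C)[Si](C)(C)Cl
Why: Standard silylation, giving an ether that should survive the organolithium steps and the thermal key step.

Step 9
Reactants: 15 tert-butyl{[(2R,3S)-3-(3,5-dimethoxyphenyl)butan-2-yl]oxy}dimethylsilane
Product: 16 {[(2R,3S)-3-(2-bromo-3,5-dimethoxyphenyl)butan-2-yl]oxy}(tert-butyl)dimethylsilane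
Conditions: NBS (1.0 equiv), MeCN, 0 °C
Reagents that add atoms: N-bromosuccinimide, O=C1CCC(=O)N1Br
Why: Electrophilic aromatic bromination should go para to one methoxy group and next to the side chain (the two such positions are equivalent) rather than between the two methoxy groups, as is usual for 5-alkylresorcinol dimethyl ethers.

Step 10
Reactants: 16 {[(2R,3S)-3-(2-bromo-3,5-dimethoxyphenyl)butan-2-yl]oxy}(tert-butyl)dimethylsilane
Product: 18 tert-butyl{[(2R,3S)-3-(3,5-dimethoxy-2-methylphenyl)butan-2-yl]oxy}dimethylsilane, via 2-lithioarene 17 (not isolated)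
Conditions: n-BuLi, THF, −78 °C; MeI, −78 → 0 °C
Reagents that add atoms: iodomethane, CI
Why: Bromine–lithium exchange followed by methylation of the aryllithium places the future C5 methyl group exactly at the brominated carbon.

Step 11
Reactants: 18 tert-butyl{[(2R,3S)-3-(3,5-dimethoxy-2-methylphenyl)butan-2-yl]oxy}dimethylsilane
Product: 20 4-[(2S,3R)-3-(tert-butyldimethylsilyloxy)butan-2-yl]-2,6-dimethoxy-3-methylbenzaldehyde, via 4-lithioarene 19 (not isolated)
Conditions: n-BuLi, TMEDA, THF, 0 °C; DMF, 0 °C → rt; then H2O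
Reagents that add atoms: N,N-dimethylformamide, CN(C)C=O
Why: Directed ortho-metalation removes the most acidic ring hydrogen, the one between the two methoxy groups, and the aryllithium is formylated with DMF, which places the future bridge carbon.

Step 12
Reactants: 20 4-[(2S,3R)-3-(tert-butyldimethylsilyloxy)butan-2-yl]-2,6-dimethoxy-3-methylbenzaldehyde
Product: 21 {4-[(2S,3R)-3-(tert-butyldimethylsilyloxy)butan-2-yl]-2,6-dimethoxy-3-methylphenyl}methanol
Conditions: NaBH4, MeOH, 0 °C
Reagents that add atoms: none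
Why: Borohydride reduction of an aryl aldehyde to the benzylic alcohol, with no other reducible group present.

Step 13
Reactants: 21 {4-[(2S,3R)-3-(tert-butyldimethylsilyloxy)butan-2-yl]-2,6-dimethoxy-3-methylphenyl}methanol
Product: 22 {[(2R,3S)-3-[4-(bromomethyl)-3,5-dimethoxy-2-methylphenyl]butan-2-yl]oxy}(tert-butyl)dimethylsilane
Conditions: CBr4, PPh3, CH2Cl2, 0 °C; used at once
Reagents that add atoms: carbon tetrabromide, BrC(Br)(Br)Br
Why: Appel bromination converts the benzylic alcohol into the bromide under neutral conditions that should spare the TBS ether.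

Step 14
Reactants: 22 {[(2R,3S)-3-[4-(bromomethyl)-3,5-dimethoxy-2-methylphenyl]butan-2-yl]oxy}(tert-butyl)dimethylsilane; 23 methyl 3-oxopentanoate
Product: 25 methyl 2-({4-[(2S,3R)-3-(tert-butyldimethylsilyloxy)butan-2-yl]-2,6-dimethoxy-3-methylphenyl}methyl)-3-oxopentanoate (C2 epimers), via sodium enolate of 23 24 (not isolated)
Conditions: 23 (2 equiv), NaH, THF, 0 °C; then 22, 0 °C → rt
Reagents that add atoms: none
Why: C-alkylation of a β-ketoester enolate with a reactive benzylic bromide, with excess enolate to suppress double alkylation; the new C2 centre becomes sp2 later and needs no control.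

Step 15
Reactants: 25 methyl 2-(arylmethyl)-3-oxopentanoate (as named in step 14)
Product: 26 methyl 2-({4-[(2S,3R)-3-(tert-butyldimethylsilyloxy)butan-2-yl]-2,6-dimethoxy-3-methylphenyl}methyl)-3-(trimethylsilyloxy)pent-2-enoate (E/Z)
Conditions: TMSCl, Et3N, toluene, rt
Reagents that add atoms: chlorotrimethylsilane, C[Si](C)(C)Cl
Why: O-silylation of the β-ketoester under equilibrating amine conditions should give the conjugated β-silyloxy enoate, the first stage of the usual two-stage bis-silyl dienol ether preparation.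

Step 16
Reactants: 26 methyl 2-(arylmethyl)-3-(trimethylsilyloxy)pent-2-enoate (as named in step 15)
Product: 28 1-methoxy-1,3-bis(trimethylsilyloxy)penta-1,3-diene bearing the {4-[(2S,3R)-3-(tert-butyldimethylsilyloxy)butan-2-yl]-2,6-dimethoxy-3-methylphenyl}methyl group on C2 (alkene geometries not fixed), via lithium dienolate 27 (not isolated)
Conditions: LDA, THF, −78 °C; TMSCl, −78 → 0 °C; pentane, filtration; used crude
Reagents that add atoms: chlorotrimethylsilane, C[Si](C)(C)Cl
Why: γ-Deprotonation of the β-silyloxy enoate with LDA and O-silylation of the dienolate is the standard preparation of 1-alkoxy-1,3-bis(silyloxy)dienes, and the terminal methyl is expected cis to the silyloxy group.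

Step 17
Reactants: 28 bis-silyl diene (as named in step 16); 8 methyl (4S,5R)-5-(tert-butyldimethylsilyloxy)-4-methylhex-2-ynoate
Product: 30 methyl 3-({4-[(2S,3R)-3-(tert-butyldimethylsilyloxy)butan-2-yl]-2,6-dimethoxy-3-methylphenyl}methyl)-6-[(2S,3R)-3-(tert-butyldimethylsilyloxy)butan-2-yl]-2,4-dihydroxy-5-methylbenzoate, via bis-silylated cyclohexadiene cycloadduct 29 (not isolated)
Conditions: 8 (1.5 equiv), toluene (conc.), sealed tube, 130 °C; then 0.1 M HCl, THF, 0 °C
Reagents that add atoms: none
Why: The electron-rich diene 28 and ynoate 8 should combine in a polarised, asynchronous thermal [4+2] cycloaddition in which the methyl-bearing diene terminus (future C5′) bonds to the ynoate β-carbon (future C4a′) and the silyl ketene acetal carbon (future C8′) bonds to the α-carbon (future C8a′), giving cyclohexa-1,4-diene 29. The closest known reaction type is the Diels–Alder/aromatisation of 1-alkoxy-1,3-bis(silyloxy)-1,3-dienes with alkynoates to give 2,4-dihydroxybenzoates. The right benzene ring is closed in this intermolecular [4+2] mode, both ring bonds in one operation, and is aromatised by collapse of the mixed silyl methyl ketal at C8′ with loss of methanol and the C5′ hydrogen; the remaining aryl trimethylsilyl ether is hydrolysed on the mildly acidic work-up, which should leave both TBS ethers in place. No new stereocentre survives, because the two sp3 ring carbons of 29 become aromatic, and the (2S,3R) diads of both arms lie outside the reacting atoms and have no hydrogen that is acidic under neutral thermal conditions. The step needs one regiochemistry (ester next to the arm and para to one hydroxyl), which is secured by matching the largest HOMO coefficient at the diene terminus with the largest LUMO coefficient at the ynoate β-carbon, the normal outcome for 1,3-dioxygenated dienes with propiolate-type dienophiles; the expected Z enol ether geometry turns the terminal methyl outward so that the s-cis conformer is accessible.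

Step 18
Reactants: 30 methyl resorcylate (as named in step 17)
Product: 32 (3R,4S)-6,8-dihydroxy-7-({4-[(2S,3R)-3-hydroxybutan-2-yl]-2,6-dimethoxy-3-methylphenyl}methyl)-3,4,5-trimethylisochroman-1-one, via desilylated seco diol ester 31 (not isolated)
Conditions: HCl, MeOH, 40 °C; then TsOH (cat.), toluene, 80 °C
Reagents that add atoms: none
Why: Acidic methanolysis removes both TBS ethers, and acid-catalysed intramolecular transesterification of the ortho ester by the freed right-arm alcohol closes the six-membered lactone (6-exo-trig) with retention at both centres, the left-arm alcohol having no ester within reach.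

Step 19
Reactants: 32 (3R,4S)-6,8-dihydroxy-7-({4-[(2S,3R)-3-hydroxybutan-2-yl]-2,6-dimethoxy-3-methylphenyl}methyl)-3,4,5-trimethylisochroman-1-one
Product: 33 (3R,4S)-7-({2,6-dihydroxy-4-[(2S,3R)-3-hydroxybutan-2-yl]-3-methylphenyl}methyl)-6,8-dihydroxy-3,4,5-trimethylisochroman-1-one
Conditions: BBr3 (8 equiv), CH2Cl2, −78 → 0 °C; then H2O
Reagents that add atoms: none
Why: Lewis-acid ether cleavage with BBr3 should demethylate both aryl methyl ethers, while the lactone survives and the phenols and the alcohol, held as borates, are released on aqueous work-up.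

Step 20
Reactants: 33 (3R,4S)-7-({2,6-dihydroxy-4-[(2S,3R)-3-hydroxybutan-2-yl]-3-methylphenyl}methyl)-6,8-dihydroxy-3,4,5-trimethylisochroman-1-one
Product: 35 Dicitrinone G, via 1-ethoxyisochroman cyclic acetal 34 (not isolated)
Conditions: HC(OEt)3, TFA (cat.), CH2Cl2, 0 °C → rt; then H2O
Reagents that add atoms: triethyl orthoformate, CCOC(OCC)OCC
Why: Acid-promoted electrophilic formylation of the resorcinol by the orthoformate at its only free ring carbon (C8a, ortho and para to the hydroxyls), capture by the arm alcohol as a cyclic acetal and loss of ethanol should give the quinone methide, a known annulation of 5-(3-hydroxybutan-2-yl)resorcinols that does not involve C3 or C4.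

**Compound list**
1 | methyl (R)-3-hydroxybutanoate | C[C@@H](O)CC(=O)OC | starting material
2 | dilithium alkoxide enolate of 1 | C[C@@H]([O-])C=C([O-])OC.[Li+].[Li+] | intermediate
3 | methyl (2R,3R)-3-hydroxy-2-methylbutanoate | COC(=O)[C@H](C)[C@@H](C)O | intermediate
4 | methyl (2R,3R)-3-(tert-butyldimethylsilyloxy)-2-methylbutanoate | COC(=O)[C@H](C)[C@@H](C)O[Si](C)(C)C(C)(C)C | intermediate
5 | (2R,3R)-3-(tert-butyldimethylsilyloxy)-2-methylbutanal | O=C[C@H](C)[C@@H](C)O[Si](C)(C)C(C)(C)C | intermediate
6 | (3S,4R)-4-(tert-butyldimethylsilyloxy)-3-methylpent-1-yne | C#C[C@H](C)[C@@H](C)O[Si](C)(C)C(C)(C)C | intermediate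
7 | lithium acetylide of 6 | [Li]C#C[C@H](C)[C@@H](C)O[Si](C)(C)C(C)(C)C | intermediate
8 | methyl (4S,5R)-5-(tert-butyldimethylsilyloxy)-4-methylhex-2-ynoate | COC(=O)C#C[C@H](C)[C@@H](C)O[Si](C)(C)C(C)(C)C | intermediate
9 | 1-bromo-3,5-dimethoxybenzene | COc1cc(Br)cc(OC)c1 | starting material
10 | (2S,3S)-2,3-epoxybutane | C[C@@H]1O[C@H]1C | starting material
11 | 3,5-dimethoxyphenylmagnesium bromide | COc1cc([Mg]Br)cc(OC)c1 | intermediate
12 | (2S,3S)-3-(3,5-dimethoxyphenyl)butan-2-ol | COc1cc(OC)cc([C@H](C)[C@H](C)O)c1 | intermediate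
13 | (2R,3S)-3-(3,5-dimethoxyphenyl)butan-2-yl 4-nitrobenzoate | COc1cc(OC)cc([C@H](C)[C@@H](C)OC(=O)c2ccc([N+](=O)[O-])cc2)c1 | intermediate
14 | (2R,3S)-3-(3,5-dimethoxyphenyl)butan-2-ol | COc1cc(OC)cc([C@H](C)[C@@H](C)O)c1 | intermediate
15 | tert-butyl{[(2R,3S)-3-(3,5-dimethoxyphenyl)butan-2-yl]oxy}dimethylsilane | COc1cc(OC)cc([C@H](C)[C@@H](C)O[Si](C)(C)C(C)(C)C)c1 | intermediate
16 | {[(2R,3S)-3-(2-bromo-3,5-dimethoxyphenyl)butan-2-yl]oxy}(tert-butyl)dimethylsilane | COc1cc(OC)c(Br)c([C@H](C)[C@@H](C)O[Si](C)(C)C(C)(C)C)c1 | intermediate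
17 | 2-lithio derivative of 15 (lithium at the former C–Br carbon) | COc1cc(OC)c([Li])c([C@H](C)[C@@H](C)O[Si](C)(C)C(C)(C)C)c1 | intermediate
18 | tert-butyl{[(2R,3S)-3-(3,5-dimethoxy-2-methylphenyl)butan-2-yl]oxy}dimethylsilane | COc1cc(OC)c(C)c([C@H](C)[C@@H](C)O[Si](C)(C)C(C)(C)C)c1 | intermediate
19 | 4-lithio derivative of 18 (lithium between the two methoxy groups) | COc1cc([C@H](C)[C@@H](C)O[Si](C)(C)C(C)(C)C)c(C)c(OC)c1[Li] | intermediate
20 | 4-[(2S,3R)-3-(tert-butyldimethylsilyloxy)butan-2-yl]-2,6-dimethoxy-3-methylbenzaldehyde | COc1cc([C@H](C)[C@@H](C)O[Si](C)(C)C(C)(C)C)c(C)c(OC)c1C=O | intermediate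
21 | {4-[(2S,3R)-3-(tert-butyldimethylsilyloxy)butan-2-yl]-2,6-dimethoxy-3-methylphenyl}methanol | COc1cc([C@H](C)[C@@H](C)O[Si](C)(C)C(C)(C)C)c(C)c(OC)c1CO | intermediate
22 | {[(2R,3S)-3-[4-(bromomethyl)-3,5-dimethoxy-2-methylphenyl]butan-2-yl]oxy}(tert-butyl)dimethylsilane | COc1cc([C@H](C)[C@@H](C)O[Si](C)(C)C(C)(C)C)c(C)c(OC)c1CBr | intermediate
23 | methyl 3-oxopentanoate | CCC(=O)CC(=O)OC | starting material
24 | sodium enolate of methyl 3-oxopentanoate | CCC(=O)C=C([O-])OC.[Na+] | intermediate
25 | methyl 2-({4-[(2S,3R)-3-(tert-butyldimethylsilyloxy)butan-2-yl]-2,6-dimethoxy-3-methylphenyl}methyl)-3-oxopentanoate (C2 epimers) | CCC(=O)C(Cc1c(OC)cc([C@H](C)[C@@H](C)O[Si](C)(C)C(C)(C)C)c(C)c1OC)C(=O)OC | intermediate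
26 | methyl 2-(arylmethyl)-3-(trimethylsilyloxy)pent-2-enoate, aryl as in 25 (E/Z) | CCC(O[Si](C)(C)C)=C(Cc1c(OC)cc([C@H](C)[C@@H](C)O[Si](C)(C)C(C)(C)C)c(C)c1OC)C(=O)OC | intermediate
27 | lithium dienolate of 26 | CC=C(O[Si](C)(C)C)C(Cc1c(OC)cc([C@H](C)[C@@H](C)O[Si](C)(C)C(C)(C)C)c(C)c1OC)=C([O-])OC.[Li+] | intermediate
28 | 2-(arylmethyl)-1-methoxy-1,3-bis(trimethylsilyloxy)penta-1,3-diene, aryl as in 25 (alkene geometries not fixed) | CC=C(O[Si](C)(C)C)C(Cc1c(OC)cc([C@H](C)[C@@H](C)O[Si](C)(C)C(C)(C)C)c(C)c1OC)=C(OC)O[Si](C)(C)C | intermediate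
29 | cyclohexa-1,4-diene cycloadduct of 28 and 8 (two ring sp3 centres unassigned) | COC(=O)C1=C([C@H](C)[C@@H](C)O[Si](C)(C)C(C)(C)C)C(C)C(O[Si](C)(C)C)=C(Cc2c(OC)cc([C@H](C)[C@@H](C)O[Si](C)(C)C(C)(C)C)c(C)c2OC)C1(OC)O[Si](C)(C)C | intermediate
30 | methyl 3-({4-[(2S,3R)-3-(tert-butyldimethylsilyloxy)butan-2-yl]-2,6-dimethoxy-3-methylphenyl}methyl)-6-[(2S,3R)-3-(tert-butyldimethylsilyloxy)butan-2-yl]-2,4-dihydroxy-5-methylbenzoate | COC(=O)c1c(O)c(Cc2c(OC)cc([C@H](C)[C@@H](C)O[Si](C)(C)C(C)(C)C)c(C)c2OC)c(O)c(C)c1[C@H](C)[C@@H](C)O[Si](C)(C)C(C)(C)C | intermediate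
31 | methyl 2,4-dihydroxy-6-[(2S,3R)-3-hydroxybutan-2-yl]-3-({4-[(2S,3R)-3-hydroxybutan-2-yl]-2,6-dimethoxy-3-methylphenyl}methyl)-5-methylbenzoate | COC(=O)c1c(O)c(Cc2c(OC)cc([C@H](C)[C@@H](C)O)c(C)c2OC)c(O)c(C)c1[C@H](C)[C@@H](C)O | intermediate
32 | (3R,4S)-6,8-dihydroxy-7-({4-[(2S,3R)-3-hydroxybutan-2-yl]-2,6-dimethoxy-3-methylphenyl}methyl)-3,4,5-trimethylisochroman-1-one | COc1cc([C@H](C)[C@@H](C)O)c(C)c(OC)c1Cc1c(O)c(C)c2c(c1O)C(=O)O[C@H](C)[C@H]2C | intermediate
33 | (3R,4S)-7-({2,6-dihydroxy-4-[(2S,3R)-3-hydroxybutan-2-yl]-3-methylphenyl}methyl)-6,8-dihydroxy-3,4,5-trimethylisochroman-1-one | Cc1c(O)c(Cc2c(O)c(C)c3c(c2O)C(=O)O[C@H](C)[C@H]3C)c(O)cc1[C@H](C)[C@@H](C)O | intermediate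
34 | (3R,4S)-7-{[(3R,4S)-1-ethoxy-6,8-dihydroxy-3,4,5-trimethylisochroman-7-yl]methyl}-6,8-dihydroxy-3,4,5-trimethylisochroman-1-one (C1 epimers) | Cc1c2c(C(OCC)O[C@H](C)[C@H]2C)c(O)c(Cc3c(O)c(C)c4c(c3O)C(=O)O[C@H](C)[C@H]4C)c1O | intermediate
35 | Dicitrinone G | CC1=C2C(=CO[C@H](C)[C@H]2C)C(=O)C(Cc2c(O)c(C)c3c(c2O)C(=O)O[C@H](C)[C@H]3C)=C1O | target

**Step count and risks**
Total: 20 steps. Longest linear sequence: 15 steps (steps 6–20, from 1-bromo-3,5-dimethoxybenzene); the ynoate branch (steps 1–5) joins at step 17.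

Steps most likely to fail:

1. Step 17. The cycloaddition may be too slow at temperatures the diene tolerates: the benzylic group on the central diene carbon crowds the s-cis conformer and the ynoate β-carbon carries a branched chain, so desilylation or silyl migration of the diene may outrun ring formation. Fallback: build the right ring without the bridge and attach the bridge afterwards. It sets out from methyl 3-oxopentanoate 23, ynoate 8 and benzylic alcohol 21, and comes back at 30. Compound 23 is silylated (TMSCl, Et3N) to methyl 3-(trimethylsilyloxy)pent-2-enoate F1, deprotonated with LDA to its lithium dienolate F2 and silylated to the unhindered 1-methoxy-1,3-bis(trimethylsilyloxy)penta-1,3-diene F3. Heating F3 with 8 and mild acid work-up should give, through the cyclohexadiene cycloadduct F4, methyl 6-[(2S,3R)-3-(tert-butyldimethylsilyloxy)butan-2-yl]-2,4-dihydroxy-5-methylbenzoate F5, whose only free ring position lies between the two hydroxyls. Acid-catalysed Friedel–Crafts benzylation of F5 with 21 (Sc(OTf)3 cat., CH2Cl2/MeNO2, 0 °C) at that position then gives 30.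

2. Step 19. The bromoborate formed from the free secondary alcohol of the left arm may ionise while the two hindered methyl ethers are still being cleaved, leading to bromide substitution, elimination towards the styrene or loss of configuration at C3. Fallback: take the alcohol out of play as an ester. It sets out from 32 and comes back at 33. Acetylation (Ac2O, pyridine, DMAP) gives the (2R,3S)-3-aryl-butan-2-yl acetate with 6′,8′-diacetoxy lactone F6; BBr3 at −78 → −20 °C then cleaves only the aryl methyl ethers to give the left-ring bis-phenol triacetate F7; methanolysis of the three acetates (K2CO3, MeOH, then aq. HCl to re-close any opened lactone) gives 33.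

3. Step 14. The electron-rich 2,6-dimethoxybenzylic bromide may ionise before or during the alkylation, leading to self-condensation at its free ring position, O-alkylation or double alkylation instead of clean C-alkylation. Fallback: avoid the bromide by condensation and reduction. It sets out from aldehyde 20 and methyl 3-oxopentanoate 23 and comes back at 25. Knoevenagel condensation (piperidine, AcOH, toluene, Dean–Stark) gives methyl 2-(arylmethylidene)-3-oxopentanoate F8, and hydrogenation of its conjugated C=C bond (H2, Pd/C, EtOAc) gives 25.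

**Further compounds**
F1 | step 17 | methyl 3-(trimethylsilyloxy)pent-2-enoate | CCC(O[Si](C)(C)C)=CC(=O)OC
F2 | step 17 | lithium dienolate of F1 | CC=C(O[Si](C)(C)C)C=C([O-])OC.[Li+]
F3 | step 17 | 1-methoxy-1,3-bis(trimethylsilyloxy)penta-1,3-diene | CC=C(O[Si](C)(C)C)C=C(OC)O[Si](C)(C)C
F4 | step 17 | cyclohexadiene cycloadduct of F3 and 8 | COC(=O)C1=C([C@H](C)[C@@H](C)O[Si](C)(C)C(C)(C)C)C(C)C(O[Si](C)(C)C)=CC1(OC)O[Si](C)(C)C
F5 | step 17 | methyl 6-[(2S,3R)-3-(tert-butyldimethylsilyloxy)butan-2-yl]-2,4-dihydroxy-5-methylbenzoate | COC(=O)c1c(O)cc(O)c(C)c1[C@H](C)[C@@H](C)O[Si](C)(C)C(C)(C)C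
F6 | step 19 | triacetate of 32 (arm acetate and 6′,8′-diacetate) | COc1cc([C@H](C)[C@@H](C)OC(C)=O)c(C)c(OC)c1Cc1c(OC(C)=O)c(C)c2c(c1OC(C)=O)C(=O)O[C@H](C)[C@H]2C
F7 | step 19 | left-ring bis-phenol triacetate (demethylated F6) | Cc1c(O)c(Cc2c(OC(C)=O)c(C)c3c(c2OC(C)=O)C(=O)O[C@H](C)[C@H]3C)c(O)cc1[C@H](C)[C@@H](C)OC(C)=O
F8 | step 14 | methyl 2-({4-[(2S,3R)-3-(tert-butyldimethylsilyloxy)butan-2-yl]-2,6-dimethoxy-3-methylphenyl}methylidene)-3-oxopentanoate | CCC(=O)C(=Cc1c(OC)cc([C@H](C)[C@@H](C)O[Si](C)(C)C(C)(C)C)c(C)c1OC)C(=O)OC
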